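(Readings and results are simulated from invented constants; noise was put on by code.)

**The count.** If over-reacted product cost two reagent and target one, the earlier readings counted the reagent consumed.

in all of them: substrate 0.25 M

| run | reagent in the second phase | temperature | remark | time | volume of the second phase over the first |
|---|---|---|---|---|---|
| south | 1.3 equiv | 95 °C | run made earlier |  |  |
| south-east | 3 equiv | 112 °C | run made earlier |  |  |
| cedar | 2.00 equiv | 125 °C |  | 1.5 h | 2.0 |
| maple | 2.00 equiv | 100 °C |  | 1.5 h | 2.0 |

- south (time / min: over-reacted product / %, substrate / %, target / %): 8.00: 1.5, 96.3, 2.5; 12.0: 2.5, 95.2, 3.4; 20.0: 6.3, 90.6, 3.3; 30.0: 10.9, 85.8, 2.8; 50.0: 18.9, 77.7, 2.7; 80.0: 28.4, 69.7, 2.6; 120: 37.8, 61.0, 1.6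
- south-east (time / min: over-reacted product / %, substrate / %, target / %): 4.00: 2.2, 94.0, 4.1; 6.00: 4.7, 90.5, 4.2; 12.0: 13.7, 81.7, 4.1; 15.0: 18.0, 77.8, 4.0; 30.0: 37.9, 58.9, 3.3; 40.0: 49.2, 47.7, 2.4; 60.0: 67.3, 30.4, 2.0

(standard deviation of a reading: 0.3 percentage points)

- in the second phase: reagent in the second phase; everything else is in the first
- charges count per volume of the first phase; a concentration in a rate is the amount of a species over the volume of its own phase; every rate counts per litre of the first phase
- the earlier runs hold the two phases in the same ratio of volumes as the flask asked about

- which of these there is most of at the end, counted by the substrate in it, cedar (substrate / target / over-reacted product)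
- which of these there is most of at the end, counted by the substrate in it, maple (substrate / target / over-reacted product)
- amount of the one of these that there is most of at the end, in percent of the substrate charged, cedar
- amount of the one of these that there is most of at the end, in percent of the substrate charged, maple

**One constant.** I took the share of unconsumed reagent consumed per minute, a pseudo-first-order constant, and called it the drain constant. The south run gave 0.00751 min⁻¹ at its last reading. The south-east run gave 0.0101 min⁻¹. The runs differed in temperature and in charge together, so I had two ways to a new flask.

**Two ways.** By temperature, with the logarithm of the constant straight in degrees, maple got 0.00820 min⁻¹. That was maple's drain constant. By charge, on a straight line in equivalents, maple got 0.00859 min⁻¹. I divided the consumed reagent by two and dropped target. Maple then came to 52.2% over-reacted product by temperature and 53.8% by charge. They stood 1.6 percentage points apart. Both came from the same two constants, so that gap measured my choice of line and was no check on the constants.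

**Where they parted.** Cedar stood above both earlier temperatures. By charge it kept maple's number. By temperature its constant was 0.0127 min⁻¹, which gave 68.2%. So I looked inside the south-east run. From 40.0 min to 60.0 min it held less unconsumed reagent than maple's charge, yet it ran at 0.00991 min⁻¹, above the charge line. I judged that the charge way cheated, and I kept temperature, though for cedar it was an extrapolation.

**The forecast.** It read “This points to a transfer-limited process, first order in reagent”. It named over-reacted product for cedar at 66% and over-reacted product for maple at 51%. My own numbers differed: 68.2% for cedar stood above its value, and 52.2% for maple stood above its value.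

**The flasks.** Cedar gave over-reacted product at 61.7%, and maple gave over-reacted product at 52.9%, both within the forecast's margins.

    reagent in the reaction phase ⇌ reagent in the second phase, rate k1*([reagent in the reaction phase] - [reagent in the second phase]/K1) per volume of the first phase (partition coefficient = 1.80, kL = 7.59 × 10⁻⁴ s⁻¹)
    reagent in the reaction phase + target → over-reacted product (k = 0.170 M⁻¹ s⁻¹, Ea = 69.0 kJ mol⁻¹)
    substrate + reagent in the reaction phase ⇌ target (K = 2.00 M⁻¹, k = 1.10 M⁻¹ s⁻¹, Ea = 60.0 kJ mol⁻¹, ΔH = 33.0 kJ mol⁻¹)
    (constants at 100 °C)

**Shorter maple.** Maple's end read back as 0.00859 min⁻¹, against my 0.00820 min⁻¹. A change of time could turn the forecast's choice, so I took maple read at 40 min. My constant put over-reacted product there at 28.0%, which left substrate ahead. That flask held 28.0% over-reacted product, and its largest part was substrate, at 69%.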